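**Retrosynthetic overview**
- C11–C12 is cut first. A bicyclic C11 aldehyde is joined to (2E,6E)-farnesylbarium chloride by α-selective carbonyl allylation, and the C11 hydroxyl is then removed by Barton–McCombie reduction.
- In the aldehyde, the C8 carbinol comes from MeCeCl2 addition to a C8 ketone, C9–C11 from alkoxymethylation of the C8=C9 silyl enol ether, and the C10 methyl from cuprate addition to a bicyclic enone. All three groups enter on the convex face, cis to H-5.
- Ring A is bought as 3-methylcyclohexenone, and conjugate methylation makes the gem-dimethyl carbon. Ring B is closed second, by Mukaiyama–Michael addition to methyl vinyl ketone followed by aldol condensation.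
- The enone has one stereocentre (C5). It is resolved with (S)-N,S-dimethyl-S-phenylsulfoximine, and every other centre is relayed from it.
- Both side-chain E double bonds are bought with (2E,6E)-farnesol.

**Assumption:** the SMILES is read literally, so H-5 and the C10 methyl are cis (cis-decalin, 1R,2R,4aR,8aS) and trans-fused sclareolide or sclareol cannot serve as starting material. Terpenoid numbering is used: C4 gem-dimethyl, C5 ring-fusion CH, C8 carbinol, C9 side-chain carbon, C10 ring-fusion C–Me, side chain from C11.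

**Step 1**
Reactants: 1 3-methylcyclohex-2-en-1-one
Product: 2 [(3,3-dimethylcyclohex-1-en-1-yl)oxy]trimethylsilane
Conditions: MeMgBr, CuBr·SMe2 (5 mol %), TMSCl, DMPU, THF, −78 → 0 °C; Et3N, aq NaHCO3
Reagents that add atoms: methylmagnesium bromide (C[Mg]Br); chlorotrimethylsilane (C[Si](C)(C)Cl)
Why: Copper-catalysed conjugate addition accelerated by TMSCl builds the gem-dimethyl carbon C4 and fixes the enolate regiospecifically on the hindered side (C5=C10) as its silyl enol ether, and no stereocentre is formed.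

**Step 2**
Reactants: 2 [(3,3-dimethylcyclohex-1-en-1-yl)oxy]trimethylsilane; 3 but-3-en-2-one (methyl vinyl ketone)
Product: 4 (±)-3,3-dimethyl-2-(3-oxobutyl)cyclohexan-1-one
Conditions: BF3·OEt2 (20 mol %), i-PrOH (1.1 equiv), CH2Cl2/MeNO2, −78 → −20 °C
Reagents that add atoms: none
Why: In this Mukaiyama–Michael addition only the silyl enol ether carbon C5 can attack the BF3-activated enone while i-PrOH takes up the silyl group, and the new centre C5 is racemic at this stage.

**Step 3**
Reactants: 4 (±)-3,3-dimethyl-2-(3-oxobutyl)cyclohexan-1-one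
Product: 5 (±)-5,5-dimethyl-4,4a,5,6,7,8-hexahydronaphthalen-2(3H)-one
Conditions: KOH (0.5 equiv), MeOH, reflux
Reagents that add atoms: none
Why: Intramolecular aldol condensation (the closing half of a Robinson annulation) is driven by irreversible dehydration to the six-membered conjugated enone and closes ring B, with C5 still racemic.

**Step 4**
Reactants: 5 (±)-5,5-dimethyl-4,4a,5,6,7,8-hexahydronaphthalen-2(3H)-one; 6 (S)-N,S-dimethyl-S-phenylsulfoximine
Product: 8 (4aR)-5,5-dimethyl-2-{[(S)-N-methyl-S-phenylsulfonimidoyl]methyl}-2,3,4,4a,5,6,7,8-octahydronaphthalen-2-ol (separated diastereomer; carbinol centre unassigned because it is destroyed in step 5), via lithiated sulfoximine 7 (not isolated)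
Conditions: 6, n-BuLi, THF, −78 °C; 5, −78 °C; H2O; silica gel separation of the diastereomers
Reagents that add atoms: none
Why: 1,2-Addition of the enantiopure sulfoximine carbanion (Johnson ketone resolution) converts the racemate into diastereomeric β-hydroxysulfoximines that differ at C5 and separate by chromatography, and the adduct of the (4aR)-enone is kept after assignment by X-ray analysis.

**Step 5**
Reactants: 8 (4aR)-β-hydroxysulfoximine adduct
Product: 9 (4aR)-5,5-dimethyl-4,4a,5,6,7,8-hexahydronaphthalen-2(3H)-one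
Conditions: toluene, reflux
Reagents that add atoms: none
Why: Thermal retro-addition of the β-hydroxysulfoximine releases the enone under neutral conditions that cannot touch the γ-stereocentre C5, so a single enantiomer and the reusable auxiliary are obtained.

**Step 6**
Reactants: 9 (4aR)-5,5-dimethyl-4,4a,5,6,7,8-hexahydronaphthalen-2(3H)-one
Product: 10 trimethyl{[(4aR,8aS)-5,5,8a-trimethyl-3,4,4a,5,6,7,8,8a-octahydronaphthalen-2-yl]oxy}silane
Conditions: MeLi (2.4 equiv), CuI (1.2 equiv), Et2O, 0 °C; TMSCl, 9, −78 → −20 °C; Et3N, aq NaHCO3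
Reagents that add atoms: methyllithium ([Li]C), used as Me2CuLi; chlorotrimethylsilane (C[Si](C)(C)Cl)
Why: In this Gilman cuprate conjugate addition with silyl trapping, the methyl group reaches C10 anti to the bulky quaternary C4 substituent on the neighbouring γ-carbon, that is on the face of H-5, which sets the cis ring fusion and locks the enolate at C8=C9.

**Step 7**
Reactants: 10 silyl enol ether
Product: 11 (1S,4aR,8aS)-1-[(benzyloxy)methyl]-5,5,8a-trimethyloctahydronaphthalen-2(1H)-one
Conditions: BnOCH2Cl, ZnBr2 (20 mol %), CH2Cl2, −40 → −10 °C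
Reagents that add atoms: benzyl chloromethyl ether (ClCOCc1ccccc1)
Why: In this Mukaiyama-type alkoxymethylation the benzyloxymethyl oxocarbenium ion attacks C9 axially on the convex face, anti to the pseudo-axial C1 methylene of the folded ring A, so C11 ends up cis to H-5 and the C10 methyl, and the cold non-basic medium avoids epimerisation.

**Step 8**
Reactants: 11 benzyloxymethyl ketone
Product: 12 (1S,2R,4aR,8aS)-1-[(benzyloxy)methyl]-2,5,5,8a-tetramethyldecahydronaphthalen-2-ol
Conditions: CeCl3 (anhydrous), MeLi, THF, −78 °C; 11, −78 °C; H2O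
Reagents that add atoms: methyllithium ([Li]C), used as MeCeCl2
Why: In this organocerium 1,2-addition the low basicity prevents enolisation at C9 and loss of benzyl alcohol, and because axial approach is blocked by the syn-axial C1 methylene the methyl group enters equatorially from the convex face to give the 8β-methyl 8α-hydroxy centre.

**Step 9**
Reactants: 12 tertiary alcohol
Product: 13 {[(1S,2R,4aR,8aS)-1-[(benzyloxy)methyl]-2,5,5,8a-tetramethyldecahydronaphthalen-2-yl]oxy}triethylsilane
Conditions: TESOTf, 2,6-lutidine, CH2Cl2, 0 °C → rt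
Reagents that add atoms: triethylsilyl triflate (CC[Si](CC)(CC)OS(=O)(=O)C(F)(F)F)
Why: Silyl triflate silylation is strong enough for a hindered tertiary alcohol, and it masks O-8 so that C11 will later carry the only free hydroxyl, with no stereocentre touched.

**Step 10**
Reactants: 13 benzyl ether
Product: 14 [(1S,2R,4aR,8aS)-2,5,5,8a-tetramethyl-2-(triethylsilyloxy)decahydronaphthalen-1-yl]methanol
Conditions: H2 (1 atm), Pd/C, EtOAc, rt
Reagents that add atoms: none
Why: Catalytic hydrogenolysis removes the benzyl group while no olefin is yet present, and the silyl ether is stable in the aprotic solvent.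

**Step 11**
Reactants: 14 primary alcohol
Product: 15 (1R,2R,4aR,8aS)-2,5,5,8a-tetramethyl-2-(triethylsilyloxy)decahydronaphthalene-1-carbaldehyde
Conditions: n-Pr4N[RuO4] (5 mol %), NMO, 4 Å MS, CH2Cl2, rt
Reagents that add atoms: none
Why: Ley–Griffith oxidation is neutral and stops at the aldehyde, so C9 is not epimerised and the silyl ether survives.

**Step 12**
Reactants: 16 (2E,6E)-farnesol
Product: 17 (2E,6E)-farnesyl chloride
Conditions: NCS, Me2S, CH2Cl2, −30 → 0 °C
Reagents that add atoms: N-chlorosuccinimide (O=C1CCC(=O)N1Cl)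
Why: Corey–Kim chlorination displaces the alkoxysulfonium group by direct substitution at the primary carbon, without allylic transposition or loss of E geometry.

**Step 13**
Reactants: 15 bicyclic aldehyde; 17 (2E,6E)-farnesyl chloride
Product: 19 (3E,7E)-1-[(1S,2R,4aR,8aS)-2,5,5,8a-tetramethyl-2-(triethylsilyloxy)decahydronaphthalen-1-yl]-4,8,12-trimethyltrideca-3,7,11-trien-1-ol (C11 epimers), via farnesylbarium chloride 18 (not isolated)
Conditions: Li, biphenyl, THF, rt; BaI2 (anhydrous), rt, 30 min; 17, −78 °C; 15, −78 °C; aq NH4Cl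
Reagents that add atoms: none
Why: In this carbonyl allylation the allylbarium reagent reacts at −78 °C through its unsubstituted α-terminus with retention of the E double bond, γ-attack would put a quaternary carbon beside a very crowded carbinol, and the new C11 centre forms as an epimer mixture that does not matter because it is removed in step 15.

**Step 14**
Reactants: 19 C11 carbinol
Product: 21 O-{(3E,7E)-1-[(1S,2R,4aR,8aS)-2,5,5,8a-tetramethyl-2-(triethylsilyloxy)decahydronaphthalen-1-yl]-4,8,12-trimethyltrideca-3,7,11-trien-1-yl} S-methyl dithiocarbonate, via sodium xanthate salt 20 (not isolated)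
Conditions: NaH, THF, 0 °C; CS2; MeI, rt
Reagents that add atoms: carbon disulfide (S=C=S); iodomethane (CI)
Why: Xanthate formation uses the smallest available electrophiles on the hindered alkoxide, and silyl migration is disfavoured because O-8 and C11 are trans-diaxial in the preferred chair.

**Step 15**
Reactants: 21 xanthate
Product: 22 triethyl{[(1R,2R,4aR,8aS)-2,5,5,8a-tetramethyl-1-[(3E,7E)-4,8,12-trimethyltrideca-3,7,11-trien-1-yl]decahydronaphthalen-2-yl]oxy}silane
Conditions: n-Bu3SnH, Et3B (20 mol %), air, toluene, rt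
Reagents that add atoms: none
Why: Barton–McCombie deoxygenation at room temperature avoids Chugaev elimination, and the secondary C11 radical is reduced by the stannane faster than it can cyclise reversibly onto the homoallylic double bond, so the olefin positions, the olefin geometries and C9 are kept.

**Step 16**
Reactants: 22 silyl ether
Product: 23 (1R,2R,4aR,8aS)-2,5,5,8a-tetramethyl-1-[(3E,7E)-4,8,12-trimethyltrideca-3,7,11-trien-1-yl]decahydronaphthalen-2-ol (target)
Conditions: n-Bu4NF, THF, 50 °C; H2O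
Reagents that add atoms: none
Why: Fluoride desilylation is non-acidic, so the tertiary alcohol does not ionise and the triene neither cyclises nor isomerises.

**Compound list**
1 | 3-methylcyclohex-2-en-1-one | CC1=CC(=O)CCC1 | starting material
2 | [(3,3-dimethylcyclohex-1-en-1-yl)oxy]trimethylsilane | C[Si](C)(C)OC1=CC(C)(C)CCC1 | intermediate
3 | but-3-en-2-one (methyl vinyl ketone) | CC(=O)C=C | starting material
4 | (±)-3,3-dimethyl-2-(3-oxobutyl)cyclohexan-1-one | CC(=O)CCC1C(=O)CCCC1(C)C | intermediate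
5 | (±)-5,5-dimethyl-4,4a,5,6,7,8-hexahydronaphthalen-2(3H)-one | O=C1C=C2CCCC(C)(C)C2CC1 | intermediate
6 | (S)-N,S-dimethyl-S-phenylsulfoximine | CN=[S@@](C)(=O)c1ccccc1 | starting material
7 | (S)-S-(lithiomethyl)-N-methyl-S-phenylsulfoximine | [Li]C[S@@](=O)(=NC)c1ccccc1 | intermediate
8 | (4aR)-5,5-dimethyl-2-{[(S)-N-methyl-S-phenylsulfonimidoyl]methyl}-2,3,4,4a,5,6,7,8-octahydronaphthalen-2-ol (carbinol centre unassigned) | CN=[S@@](=O)(c1ccccc1)CC1(O)C=C2CCCC(C)(C)[C@H]2CC1 | intermediate
9 | (4aR)-5,5-dimethyl-4,4a,5,6,7,8-hexahydronaphthalen-2(3H)-one | O=C1C=C2CCCC(C)(C)[C@H]2CC1 | intermediate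
10 | trimethyl{[(4aR,8aS)-5,5,8a-trimethyl-3,4,4a,5,6,7,8,8a-octahydronaphthalen-2-yl]oxy}silane | C[Si](C)(C)OC1=C[C@@]2(C)CCCC(C)(C)[C@H]2CC1 | intermediate
11 | (1S,4aR,8aS)-1-[(benzyloxy)methyl]-5,5,8a-trimethyloctahydronaphthalen-2(1H)-one | c1ccccc1COC[C@@H]1[C@@]2(C)CCCC(C)(C)[C@H]2CCC1=O | intermediate
12 | (1S,2R,4aR,8aS)-1-[(benzyloxy)methyl]-2,5,5,8a-tetramethyldecahydronaphthalen-2-ol | c1ccccc1COC[C@@H]1[C@@]2(C)CCCC(C)(C)[C@H]2CC[C@@]1(C)O | intermediate
13 | triethylsilyl ether of 12 | c1ccccc1COC[C@@H]1[C@@]2(C)CCCC(C)(C)[C@H]2CC[C@@]1(C)O[Si](CC)(CC)CC | intermediate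
14 | [(1S,2R,4aR,8aS)-2,5,5,8a-tetramethyl-2-(triethylsilyloxy)decahydronaphthalen-1-yl]methanol | OC[C@@H]1[C@@]2(C)CCCC(C)(C)[C@H]2CC[C@@]1(C)O[Si](CC)(CC)CC | intermediate
15 | (1R,2R,4aR,8aS)-2,5,5,8a-tetramethyl-2-(triethylsilyloxy)decahydronaphthalene-1-carbaldehyde | O=C[C@@H]1[C@@]2(C)CCCC(C)(C)[C@H]2CC[C@@]1(C)O[Si](CC)(CC)CC | intermediate
16 | (2E,6E)-farnesol | CC(C)=CCC/C(C)=C/CC/C(C)=C/CO | starting material
17 | (2E,6E)-farnesyl chloride | CC(C)=CCC/C(C)=C/CC/C(C)=C/CCl | intermediate
18 | (2E,6E)-farnesylbarium chloride | CC(C)=CCC/C(C)=C/CC/C(C)=C/C[Ba]Cl | intermediate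
19 | C11 carbinol (both C11 epimers), 8-O-TES | CC(C)=CCC/C(C)=C/CC/C(C)=C/CC(O)[C@@H]1[C@@]2(C)CCCC(C)(C)[C@H]2CC[C@@]1(C)O[Si](CC)(CC)CC | intermediate
20 | sodium O-alkyl dithiocarbonate of 19 | CC(C)=CCC/C(C)=C/CC/C(C)=C/CC(OC(=S)[S-])[C@@H]1[C@@]2(C)CCCC(C)(C)[C@H]2CC[C@@]1(C)O[Si](CC)(CC)CC.[Na+] | intermediate
21 | O-alkyl S-methyl dithiocarbonate of 19 | CC(C)=CCC/C(C)=C/CC/C(C)=C/CC(OC(=S)SC)[C@@H]1[C@@]2(C)CCCC(C)(C)[C@H]2CC[C@@]1(C)O[Si](CC)(CC)CC | intermediate
22 | triethylsilyl ether of the target | CC(C)=CCC/C(C)=C/CC/C(C)=C/CC[C@@H]1[C@@]2(C)CCCC(C)(C)[C@H]2CC[C@@]1(C)O[Si](CC)(CC)CC | intermediate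
23 | (1R,2R,4aR,8aS)-2,5,5,8a-tetramethyl-1-[(3E,7E)-4,8,12-trimethyltrideca-3,7,11-trien-1-yl]decahydronaphthalen-2-ol | CC(C)=CCC/C(C)=C/CC/C(C)=C/CC[C@@H]1[C@@]2(C)CCCC(C)(C)[C@H]2CC[C@@]1(C)O | target

**Total step count:** 16.
**Longest linear sequence:** 15 steps (steps 1–11 and 13–16).

**Steps most likely to fail**

**Step 13** (α-selective farnesylbarium addition to a very hindered aldehyde).
- The fallback sets out from 15 and comes back at 22. It replaces the carbonyl addition and the deoxygenation by an sp3–sp2 cross-coupling.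
- Wittig methylenation of 15 with Ph3P=CH2 gives the terminal alkene F1.
- Hydroboration with 9-BBN-H gives the B-alkyl-9-BBN borane F2.
- Suzuki–Miyaura coupling (PdCl2(dppf), Cs2CO3, DMF/THF/H2O) with the E-vinyl iodide F3 forms C12–C13 with retention of geometry and gives 22 directly.
- The E-vinyl iodide F3 comes from Negishi carboalumination (Me3Al, Cp2ZrCl2) and iodinolysis of the known enyne F4.

**Step 14** (derivatising the crowded C11 carbinol for radical cleavage).
- The fallback sets out from 19 and comes back at 22.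
- The lithium alkoxide of 19 (n-BuLi, THF/TMEDA) is phosphorylated with ClP(O)(NMe2)2 to the phosphorodiamidate F5.
- The C–O bond of F5 is cleaved by dissolving-metal reduction (Li, EtNH2, t-BuOH, THF, 0 °C; Ireland deoxygenation). These conditions spare isolated trisubstituted olefins and the silyl ether.

**Step 7** (C–C bond formation at the neopentyl carbon C9 without epimerisation).
- The fallback sets out from 10 and comes back at 11.
- MeLi (THF, 0 °C) cleaves the silyl enol ether to the lithium enolate F6.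
- F6 adds to monomeric formaldehyde at −78 °C in an aldol reaction on the same convex face and gives the β-hydroxy ketone F7.
- Acid-catalysed benzylation with benzyl 2,2,2-trichloroacetimidate (TfOH cat., CH2Cl2/cyclohexane, 0 °C) then gives 11.

**Further compounds**
F1 | step 13 | triethyl{[(1R,2R,4aR,8aS)-1-ethenyl-2,5,5,8a-tetramethyldecahydronaphthalen-2-yl]oxy}silane | C=C[C@@H]1[C@@]2(C)CCCC(C)(C)[C@H]2CC[C@@]1(C)O[Si](CC)(CC)CC
F2 | step 13 | B-alkyl-9-borabicyclo[3.3.1]nonane from F1 (boron on C12) | C(C[C@@H]1[C@@]2(C)CCCC(C)(C)[C@H]2CC[C@@]1(C)O[Si](CC)(CC)CC)B1C2CCCC1CCC2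
F3 | step 13 | (1E,5E)-1-iodo-2,6,10-trimethylundeca-1,5,9-triene | CC(C)=CCC/C(C)=C/CC/C(C)=C/I
F4 | step 13 | (5E)-6,10-dimethylundeca-5,9-dien-1-yne | CC(C)=CCC/C(C)=C/CCC#C
F5 | step 14 | N,N,N',N'-tetramethylphosphorodiamidate of 19 | CC(C)=CCC/C(C)=C/CC/C(C)=C/CC(OP(=O)(N(C)C)N(C)C)[C@@H]1[C@@]2(C)CCCC(C)(C)[C@H]2CC[C@@]1(C)O[Si](CC)(CC)CC
F6 | step 7 | lithium (4aR,8aS)-5,5,8a-trimethyl-3,4,4a,5,6,7,8,8a-octahydronaphthalen-2-olate | [Li]OC1=C[C@@]2(C)CCCC(C)(C)[C@H]2CC1
F7 | step 7 | (1S,4aR,8aS)-1-(hydroxymethyl)-5,5,8a-trimethyloctahydronaphthalen-2(1H)-one | OC[C@@H]1[C@@]2(C)CCCC(C)(C)[C@H]2CCC1=O
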